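**Strategy**

The route rests on cutting the C1–C6 bond of ring A, which unravels the 2,4-dioxygenated 6-propylbenzoyl unit into a linear 3,5,7-trioxodecanoyl chain already esterified to O3 of ring B. The key step exploits the alternation in ring A of the carboxyl-bearing C1, oxygenated C2 and C4, and propyl-bearing C6, the imprint of a tetraketide. In one operation an intramolecular aldol joins chain C2 to the C7 ketone and loss of one water aromatises ring A, so the crowded depside ester is made by ketene capture before ring A exists. The precursor is an aryl triketo ester of a ring B phenol whose O2, O4 and carboxyl are masked as MOM ethers and a benzyl ester.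

Key step: step 9

**Remarks on the chemistry**

- Closing ring A from the open chain sets free one molecule of water only (acyl unit C10H13O4 in 19, aroyl unit C10H11O3 in 21). The two ring A hydroxyls arise by enolisation of the chain C3 and C5 ketones.
- The ten-carbon chain is C1–C4 from dioxinone 1, C5–C6 from an acetyl unit and C7–C10 from a butanoyl unit, so an acetyl donor (acetyl chloride) is needed besides the butanoyl donor.
- Assumption: N-methoxy-N-methylbutanamide 5 and 5-propylresorcinol 8 are taken as catalogue chemicals; tautomeric polycarbonyl compounds are drawn in their keto forms.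

**Route**

Step 1
Reactants: 1 2,2,6-trimethyl-4H-1,3-dioxin-4-one; 2 acetyl chloride
Product: 4 2,2-dimethyl-6-(2-oxopropyl)-4H-1,3-dioxin-4-one, via lithium dienolate 3 (not isolated)
Conditions: LiN(SiMe3)2, THF, −78 °C; 2 (0.5 equiv), −78 °C; aq. NH4Cl
Reagents that add atoms: none
Why: Kinetic deprotonation of the 6-methyl group gives the vinylogous enolate, which is C-acylated at its γ-carbon by the acid chloride (vinylogous Claisen-type acylation), the enolate being kept in excess because 4 is the stronger acid.

Step 2
Reactants: 4 2,2-dimethyl-6-(2-oxopropyl)-4H-1,3-dioxin-4-one; 5 N-methoxy-N-methylbutanamide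
Product: 7 6-(2,4-dioxoheptyl)-2,2-dimethyl-4H-1,3-dioxin-4-one, via dilithium dianion 6 (not isolated)
Conditions: LiN(iPr)2 (2.2 equiv), THF, −78 °C; 5, −78 to 0 °C; cold dilute aq. HCl
Reagents that add atoms: none
Why: The second deprotonation places charge on the terminal methyl carbon, the most nucleophilic site of the dianion, and its acylation by the N-methoxy-N-methylamide (crossed Claisen condensation of a β-dicarbonyl dianion, Weinreb ketone synthesis) stops at the ketone because the carbonyl is released only on work-up.

Step 3
Reactants: 8 5-propylbenzene-1,3-diol (5-propylresorcinol)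
Product: 9 1,3-bis(methoxymethoxy)-5-propylbenzene
Conditions: MOMCl, iPr2NEt, CH2Cl2, 0 °C to rt
Reagents that add atoms: chloromethyl methyl ether, COCCl
Why: O-Alkylation of both phenols by the reactive α-chloro ether (Williamson-type acetal formation) installs groups that resist organolithiums and direct the two metalations that follow.

Step 4
Reactants: 9 1,3-bis(methoxymethoxy)-5-propylbenzene
Product: 12 2,6-bis(methoxymethoxy)-4-propylphenol, via aryllithium 10 (not isolated), via dimethyl arylboronate 11 (not isolated)
Conditions: n-BuLi, THF, 0 °C; B(OMe)3, −78 °C to rt; 30% H2O2, aq. NaOH, 0 °C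
Reagents that add atoms: hydrogen peroxide, OO
Why: The C2 proton is flanked by two coordinating MOM ethers, so directed ortho-metalation occurs only there, and borylation followed by peroxide-induced aryl migration from boron to oxygen (boronate oxidation) turns the C–Li bond into C–OH.

Step 5
Reactants: 12 2,6-bis(methoxymethoxy)-4-propylphenol
Product: 13 tert-butyl[2,6-bis(methoxymethoxy)-4-propylphenoxy]dimethylsilane
Conditions: TBSCl, imidazole, DMF, rt
Reagents that add atoms: tert-butyldimethylsilyl chloride, CC(C)(C)[Si](C)(C)Cl
Why: Imidazole-promoted silylation gives a fluoride-labile aryl silyl ether that tolerates alkyllithiums and is orthogonal to the MOM ethers and to the later benzyl ester.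

Step 6
Reactants: 13 tert-butyl[2,6-bis(methoxymethoxy)-4-propylphenoxy]dimethylsilane; 14 benzyl chloroformate
Product: 16 benzyl 3-(tert-butyldimethylsilyloxy)-2,4-bis(methoxymethoxy)-6-propylbenzoate, via aryllithium 15 (not isolated)
Conditions: s-BuLi, TMEDA, THF, −78 °C; solution added to 14 (3 equiv), THF, −78 °C
Reagents that add atoms: none
Why: The two free ring positions of 13 are equivalent and each is ortho to a MOM ether, so directed ortho-metalation is regiochemically unambiguous, and the hindered aryllithium is acylated once by the chloroformate under inverse addition to give the benzyl ester directly.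

Step 7
Reactants: 16 benzyl 3-(tert-butyldimethylsilyloxy)-2,4-bis(methoxymethoxy)-6-propylbenzoate
Product: 17 benzyl 3-hydroxy-2,4-bis(methoxymethoxy)-6-propylbenzoate
Conditions: Bu4NF, AcOH, THF, 0 °C
Reagents that add atoms: none
Why: Fluoride cleaves the aryl O–Si bond selectively (desilylation), and the acetic acid buffer protonates the phenoxide so that neither the benzyl ester nor the MOM acetals are affected.

Step 8
Reactants: 17 benzyl 3-hydroxy-2,4-bis(methoxymethoxy)-6-propylbenzoate; 7 6-(2,4-dioxoheptyl)-2,2-dimethyl-4H-1,3-dioxin-4-one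
Product: 19 benzyl 2,4-bis(methoxymethoxy)-6-propyl-3-(3,5,7-trioxodecanoyloxy)benzoate, via acylketene 18 (not isolated)
Conditions: PhMe, 110 °C, 7 (1.5 equiv) added in portions; concentrated and used crude
Reagents that add atoms: none
Why: Thermal retro-[4+2] fragmentation of the dioxinone expels acetone, and the resulting acylketene is captured at its ketene carbon by the phenol of 17 under neutral conditions (dioxinone thermolysis with ketene trapping), the excess of 7 covering ketene lost to self-lactonisation.

Step 9
Reactants: 19 benzyl 2,4-bis(methoxymethoxy)-6-propyl-3-(3,5,7-trioxodecanoyloxy)benzoate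
Product: 21 benzyl 3-(2,4-dihydroxy-6-propylbenzoyloxy)-2,4-bis(methoxymethoxy)-6-propylbenzoate, via aldol adduct 20 (not isolated)
Conditions: Cs2CO3 (2 equiv), THF, 0 °C to rt; then AcOH
Reagents that add atoms: none
Why: Cs2CO3 removes a proton from the C2 methylene between the ester and the C3 ketone; the enolate adds to the C7 ketone to form the C2–C7 bond (C1–C6 of ring A) in adduct 20, which loses one water by E1cB elimination, and enolisation of the C3 and C5 carbonyls then delivers the aromatic 2,4-dihydroxy-6-propylbenzoate. The closest known reaction is the biomimetic aldol aromatisation of 3,5,7-triketo esters to resorcylates, the laboratory counterpart of orsellinate-type polyketide cyclisation. Ring A closes in the 6-(enolendo)-exo-trig mode. No stereocentre remains, since the two in 20 vanish on aromatisation. The step needs the C2-to-C7 aldol to outrun attack of the C5 enolate oxygen or of the C6 carbanion on the aryl ester carbonyl (pyranone or acylphloroglucinol with loss of the ring B phenoxide) and the C8-to-C3 aldol. A ketone is a better electrophile than an ester flanked by the two ortho MOM ethers of ring B, carbonate cannot deprotonate C8, and the aprotic medium excludes transesterification.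

Step 10
Reactants: 21 benzyl 3-(2,4-dihydroxy-6-propylbenzoyloxy)-2,4-bis(methoxymethoxy)-6-propylbenzoate
Product: 22 benzyl 3-(2,4-dimethoxy-6-propylbenzoyloxy)-2,4-bis(methoxymethoxy)-6-propylbenzoate
Conditions: MeI, K2CO3, acetone, reflux
Reagents that add atoms: iodomethane, CI
Why: Williamson O-methylation of both ring A phenols (the hydrogen-bonded 2-OH needs the reflux) should be clean because ring B carries no free hydroxyl next to the depside ester, so base-induced acyl migration is impossible.

Step 11
Reactants: 22 benzyl 3-(2,4-dimethoxy-6-propylbenzoyloxy)-2,4-bis(methoxymethoxy)-6-propylbenzoate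
Product: 23 benzyl 3-(2,4-dimethoxy-6-propylbenzoyloxy)-2,4-dihydroxy-6-propylbenzoate
Conditions: HCl (2 M in MeOH), THF, rt to 40 °C
Reagents that add atoms: none
Why: Acid-catalysed acetal exchange with methanol removes both MOM groups as dimethoxymethane, while the two doubly ortho-substituted esters are too hindered for methanolysis or acyl shift and the still-esterified carboxyl cannot decarboxylate.

Step 12
Reactants: 23 benzyl 3-(2,4-dimethoxy-6-propylbenzoyloxy)-2,4-dihydroxy-6-propylbenzoate
Product: 24 3-(2,4-dimethoxy-6-propylbenzoyloxy)-2,4-dihydroxy-6-propylbenzoic acid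
Conditions: H2 (1 atm), Pd/C, EtOAc, rt
Reagents that add atoms: none
Why: Hydrogenolysis of the benzylic C–O bond frees the acid under neutral conditions at room temperature, leaving the aryl ester, the phenols and both arenes untouched.

**Compound list**

1 | 2,2,6-trimethyl-4H-1,3-dioxin-4-one | CC1=CC(=O)OC(C)(C)O1 | starting material
2 | acetyl chloride | CC(Cl)=O | starting material
3 | lithium 2,2-dimethyl-6-methylidene-6H-1,3-dioxin-4-olate (lithium dienolate of 1) | [Li]OC1=CC(=C)OC(C)(C)O1 | intermediate (not isolated)
4 | 2,2-dimethyl-6-(2-oxopropyl)-4H-1,3-dioxin-4-one | CC(=O)CC1=CC(=O)OC(C)(C)O1 | intermediate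
5 | N-methoxy-N-methylbutanamide | CCCC(=O)N(C)OC | starting material
6 | dilithium dianion of 4 (bis-enolate with terminal methylidene) | C=C(O[Li])C=C1C=C(O[Li])OC(C)(C)O1 | intermediate (not isolated)
7 | 6-(2,4-dioxoheptyl)-2,2-dimethyl-4H-1,3-dioxin-4-one | CCCC(=O)CC(=O)CC1=CC(=O)OC(C)(C)O1 | intermediate
8 | 5-propylbenzene-1,3-diol (5-propylresorcinol) | CCCc1cc(O)cc(O)c1 | starting material
9 | 1,3-bis(methoxymethoxy)-5-propylbenzene | CCCc1cc(OCOC)cc(OCOC)c1 | intermediate
10 | [2,6-bis(methoxymethoxy)-4-propylphenyl]lithium | [Li]c1c(OCOC)cc(CCC)cc1OCOC | intermediate (not isolated)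
11 | dimethyl [2,6-bis(methoxymethoxy)-4-propylphenyl]boronate | COB(OC)c1c(OCOC)cc(CCC)cc1OCOC | intermediate (not isolated)
12 | 2,6-bis(methoxymethoxy)-4-propylphenol | CCCc1cc(OCOC)c(O)c(OCOC)c1 | intermediate
13 | tert-butyl[2,6-bis(methoxymethoxy)-4-propylphenoxy]dimethylsilane | CCCc1cc(OCOC)c(O[Si](C)(C)C(C)(C)C)c(OCOC)c1 | intermediate
14 | benzyl chloroformate | O=C(Cl)OCc1ccccc1 | starting material
15 | [3-(tert-butyldimethylsilyloxy)-2,4-bis(methoxymethoxy)-6-propylphenyl]lithium | [Li]c1c(CCC)cc(OCOC)c(O[Si](C)(C)C(C)(C)C)c1OCOC | intermediate (not isolated)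
16 | benzyl 3-(tert-butyldimethylsilyloxy)-2,4-bis(methoxymethoxy)-6-propylbenzoate | CCCc1cc(OCOC)c(O[Si](C)(C)C(C)(C)C)c(OCOC)c1C(=O)OCc1ccccc1 | intermediate
17 | benzyl 3-hydroxy-2,4-bis(methoxymethoxy)-6-propylbenzoate | CCCc1cc(OCOC)c(O)c(OCOC)c1C(=O)OCc1ccccc1 | intermediate
18 | dec-1-ene-1,3,5,7-tetrone (acylketene) | CCCC(=O)CC(=O)CC(=O)C=C=O | intermediate (not isolated)
19 | benzyl 2,4-bis(methoxymethoxy)-6-propyl-3-(3,5,7-trioxodecanoyloxy)benzoate | CCCC(=O)CC(=O)CC(=O)CC(=O)Oc1c(OCOC)cc(CCC)c(C(=O)OCc2ccccc2)c1OCOC | intermediate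
20 | benzyl 3-[(2-hydroxy-4,6-dioxo-2-propylcyclohexane-1-carbonyl)oxy]-2,4-bis(methoxymethoxy)-6-propylbenzoate (transient diastereomer mixture, configuration undefined) | CCCC1(O)CC(=O)CC(=O)C1C(=O)Oc1c(OCOC)cc(CCC)c(C(=O)OCc2ccccc2)c1OCOC | intermediate (not isolated)
21 | benzyl 3-(2,4-dihydroxy-6-propylbenzoyloxy)-2,4-bis(methoxymethoxy)-6-propylbenzoate | CCCc1cc(O)cc(O)c1C(=O)Oc1c(OCOC)cc(CCC)c(C(=O)OCc2ccccc2)c1OCOC | intermediate
22 | benzyl 3-(2,4-dimethoxy-6-propylbenzoyloxy)-2,4-bis(methoxymethoxy)-6-propylbenzoate | CCCc1cc(OC)cc(OC)c1C(=O)Oc1c(OCOC)cc(CCC)c(C(=O)OCc2ccccc2)c1OCOC | intermediate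
23 | benzyl 3-(2,4-dimethoxy-6-propylbenzoyloxy)-2,4-dihydroxy-6-propylbenzoate | CCCc1cc(OC)cc(OC)c1C(=O)Oc1c(O)cc(CCC)c(C(=O)OCc2ccccc2)c1O | intermediate
24 | 3-(2,4-dimethoxy-6-propylbenzoyloxy)-2,4-dihydroxy-6-propylbenzoic acid | CCCc1cc(OC)cc(OC)c1C(=O)Oc1c(O)cc(CCC)c(C(=O)O)c1O | target

**Step count**

Total: 12 steps. Longest linear sequence: 10 steps (steps 3–12, from 8); the chain branch (steps 1–2) joins at step 8.

**Steps most likely to fail**

1. Step 9. The C5 enolate oxygen or the C6 carbanion may attack the activated aryl ester faster than C2 adds to C7, which would expel the ring B phenoxide and give a lactone or a C-acylated ring in place of ring A. Fallback: ring A is brought in ready-made, setting out from 8. O-Methylation (Me2SO4, K2CO3, acetone) should give 1,3-dimethoxy-5-propylbenzene F1. Vilsmeier–Haack formylation (POCl3, DMF) para to one methoxy group should give 2,4-dimethoxy-6-propylbenzaldehyde F2. Pinnick oxidation (NaClO2, NaH2PO4, 2-methyl-2-butene, t-BuOH/water) should give 2,4-dimethoxy-6-propylbenzoic acid F3. Oxalyl chloride with catalytic DMF should give 2,4-dimethoxy-6-propylbenzoyl chloride F4. This acylates phenol 17 (Et3N, DMAP, CH2Cl2, 40 °C) to give 22, where the route is rejoined before step 11.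

2. Step 8. The acylketene may close on itself (the C5 enol oxygen adding to the ketene carbon) faster than the hindered, weakly nucleophilic phenol captures it. Fallback: aromatise first and acylate second, setting out from 7. Et3N in CH2Cl2 should effect the aldol aromatisation on the dioxinone itself to give 7-hydroxy-2,2-dimethyl-5-propyl-4H-1,3-benzodioxin-4-one F5. Methylation (MeI, K2CO3, acetone) should give 7-methoxy-2,2-dimethyl-5-propyl-4H-1,3-benzodioxin-4-one F6, which removes the competing free phenol. Irradiation at 300 nm in CH2Cl2 with 17 present should expel acetone to give the ortho-quinone ketene 3-methoxy-6-(oxomethylidene)-5-propylcyclohexa-2,4-dien-1-one F7. This ketene has no internal nucleophile and should be captured by 17 as benzyl 3-(2-hydroxy-4-methoxy-6-propylbenzoyloxy)-2,4-bis(methoxymethoxy)-6-propylbenzoate F8. Methylation of the remaining phenol under the conditions of step 10 comes back to the route at 22.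

3. Step 6. Metalation beside the propyl group may be slow, so that incomplete lithiation, benzylic deprotonation or attack of the base at silicon erodes the conversion. Fallback: the site is fixed by electrophilic substitution, setting out from 13. N-Bromosuccinimide in MeCN at 0 °C should brominate the only activated free position to give [3-bromo-2,6-bis(methoxymethoxy)-4-propylphenoxy](tert-butyl)dimethylsilane F9. Bromine–lithium exchange (n-BuLi, THF, −78 °C) then generates the same aryllithium 15, which is quenched with 14 as in step 6 and comes back to the route at 16.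

**Further compounds**

F1 | step 9 | 1,3-dimethoxy-5-propylbenzene | CCCc1cc(OC)cc(OC)c1
F2 | step 9 | 2,4-dimethoxy-6-propylbenzaldehyde | CCCc1cc(OC)cc(OC)c1C=O
F3 | step 9 | 2,4-dimethoxy-6-propylbenzoic acid | CCCc1cc(OC)cc(OC)c1C(=O)O
F4 | step 9 | 2,4-dimethoxy-6-propylbenzoyl chloride | CCCc1cc(OC)cc(OC)c1C(=O)Cl
F5 | step 8 | 7-hydroxy-2,2-dimethyl-5-propyl-4H-1,3-benzodioxin-4-one | CCCc1cc(O)cc2OC(C)(C)OC(=O)c12
F6 | step 8 | 7-methoxy-2,2-dimethyl-5-propyl-4H-1,3-benzodioxin-4-one | CCCc1cc(OC)cc2OC(C)(C)OC(=O)c12
F7 | step 8 | 3-methoxy-6-(oxomethylidene)-5-propylcyclohexa-2,4-dien-1-one | CCCC1=CC(OC)=CC(=O)C1=C=O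
F8 | step 8 | benzyl 3-(2-hydroxy-4-methoxy-6-propylbenzoyloxy)-2,4-bis(methoxymethoxy)-6-propylbenzoate | CCCc1cc(OC)cc(O)c1C(=O)Oc1c(OCOC)cc(CCC)c(C(=O)OCc2ccccc2)c1OCOC
F9 | step 6 | [3-bromo-2,6-bis(methoxymethoxy)-4-propylphenoxy](tert-butyl)dimethylsilane | CCCc1cc(OCOC)c(O[Si](C)(C)C(C)(C)C)c(OCOC)c1Br
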